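**Retrosynthetic overview**

1. Target 33 ⇒ bis-silyl ether 32 ⇒ dialdehyde 27; each side chain comes from carbonyl allylation, cross-metathesis with 2-methylbut-2-ene and oxidation.
2. 27 ⇒ meso bis(β-hydroxy ester) 24; both quaternary carbons are set by Fráter–Seebach methylation of the ring alkoxide enolates (Me anti to O).
3. Rings A and B are closed together, in one operation, by intramolecular enolate alkylation of the acyclic bis(β-hydroxy ester) 19; no ring is formed earlier.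
4. Key disconnection: C1–C2 of each ring by intermolecular Evans syn aldol addition of chloroacetyl-oxazolidinone boron enolates, one enantiomer then the other, to the C16 (Z,Z)-dialdehyde 10.
5. 10 ⇒ butanedial + two Still–Gennari phosphonates 4; both Z-trisubstituted alkenes are fixed before any stereocentre exists.

Assumption: the structure drawn is achiral (meso: ring A 1R,2S; ring B 1S,2R; both ring alkenes Z), so "single enantiomer" is read as "this one meso diastereomer"; 11 and 14 are taken as catalogue items.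

**Route**

Step 1
Reactants: 1 methyl 2-[bis(2,2,2-trifluoroethoxy)phosphoryl]acetate; 2 1-chloro-3-iodopropane
Product: 4 methyl 2-[bis(2,2,2-trifluoroethoxy)phosphoryl]-5-chloropentanoate, via sodium phosphonoacetate carbanion 3 (not isolated)
Conditions: NaH (1.0 equiv), DMF, 0 °C; then 2, 0 °C → rt
Reagents that add atoms: none
Why: C-alkylation of the stabilised phosphonate carbanion (SN2 at the C–I end, C–Cl untouched) installs ring carbons C4–C6; the racemic α-centre is destroyed in step 3.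

Step 2
Reactants: 5 2,5-dimethoxytetrahydrofuran
Product: 6 butanedial
Conditions: H2O, 90 °C; extract, distil, use at once
Reagents that add atoms: water O
Why: Hydrolysis of the cyclic bis-acetal releases the dialdehyde, which is used fresh because it oligomerises.

Step 3
Reactants: 4 methyl 2-[bis(2,2,2-trifluoroethoxy)phosphoryl]-5-chloropentanoate (2.2 equiv); 6 butanedial
Product: 8 dimethyl (2Z,6Z)-2,7-bis(3-chloropropyl)octa-2,6-dienedioate, via potassium phosphonate carbanion 7 (not isolated)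
Conditions: KN(SiMe3)2, 18-crown-6, THF, −78 °C; then 6, −78 °C
Reagents that add atoms: none
Why: Twofold Still–Gennari (Z-selective Horner–Wadsworth–Emmons) olefination places CO2Me cis to the linker CH2 at both alkenes, which is the later exocyclic geometry.

Step 4
Reactants: 8 dimethyl (2Z,6Z)-2,7-bis(3-chloropropyl)octa-2,6-dienedioate
Product: 9 (2Z,6Z)-2,7-bis(3-chloropropyl)octa-2,6-diene-1,8-diol
Conditions: iBu2AlH (5 equiv), CH2Cl2, −78 °C; aq. potassium sodium tartrate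
Reagents that add atoms: none
Why: 1,2-Reduction of the enoates to allylic alcohols; alkene geometry and alkyl chlorides are untouched.

Step 5
Reactants: 9 (2Z,6Z)-2,7-bis(3-chloropropyl)octa-2,6-diene-1,8-diol
Product: 10 (2Z,6Z)-2,7-bis(3-chloropropyl)octa-2,6-dienedial
Conditions: TEMPO (0.2 equiv), PhI(OAc)2 (2.3 equiv), CH2Cl2, rt
Reagents that add atoms: none
Why: Oxoammonium (TEMPO) oxidation of allylic alcohols stops at the aldehyde and does not isomerise Z-enals.

Step 6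
Reactants: 10 (2Z,6Z)-2,7-bis(3-chloropropyl)octa-2,6-dienedial (3 equiv); 11 4-benzyl-3-(chloroacetyl)oxazolidin-2-one (the appropriate enantiomer for 2R,3S in 13)
Product: 13 4-benzyl-3-[(2R,3S,4Z,8Z)-2-chloro-4,9-bis(3-chloropropyl)-3-hydroxy-10-oxodeca-4,8-dienoyl]oxazolidin-2-one, via dibutylboron enolate 12 (not isolated)
Conditions: 11, Bu2BOTf (1.1 equiv), iPr2NEt (1.2 equiv), CH2Cl2, −78 → 0 °C; cannulate into 10, −78 → −30 °C; MeOH, aq. tartaric acid work-up (no peroxide)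
Reagents that add atoms: none
Why: Evans syn aldol addition (chloroacetate as acetate equivalent) through a Zimmerman–Traxler chair; the auxiliary sets C3 (future ring A C2) and a throw-away C2–Cl centre, and the threefold excess of symmetric dialdehyde (recovered) limits addition to one terminus.

Step 7
Reactants: 13 4-benzyl-3-[(2R,3S,4Z,8Z)-2-chloro-4,9-bis(3-chloropropyl)-3-hydroxy-10-oxodeca-4,8-dienoyl]oxazolidin-2-one; 14 4-benzyl-3-(chloroacetyl)oxazolidin-2-one (2.3 equiv), of the chiral sense that gives 10R,11S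
Product: 16 3,3'-[(2R,3S,4Z,8Z,10R,11S)-2,11-dichloro-4,9-bis(3-chloropropyl)-3,10-dihydroxydodeca-4,8-dienedioyl]bis(4-benzyloxazolidin-2-one), via dibutylboron enolate 15 (not isolated)
Conditions: 14, Bu2BOTf (2.3 equiv), iPr2NEt (2.6 equiv), CH2Cl2, −78 → 0 °C; then 13, −78 → −20 °C; MeOH, aq. tartaric acid work-up; chromatography
Reagents that add atoms: none
Why: A second Evans syn aldol with the enantiomeric auxiliary sets the other carbinol in the mirror-image sense, so 16 is meso; the free 3-OH is borylated in situ by the excess enolate.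

Step 8
Reactants: 16 3,3'-[(2R,3S,4Z,8Z,10R,11S)-2,11-dichloro-4,9-bis(3-chloropropyl)-3,10-dihydroxydodeca-4,8-dienedioyl]bis(4-benzyloxazolidin-2-one)
Product: 17 3,3'-[(3R,4Z,8Z,10S)-4,9-bis(3-chloropropyl)-3,10-dihydroxydodeca-4,8-dienedioyl]bis(4-benzyloxazolidin-2-one)
Conditions: Zn dust (excess), AcOH, THF, rt
Reagents that add atoms: none
Why: Reductive dehalogenation of the α-chloro imides (zinc enolate protonated by AcOH) unmasks the formal acetate aldol; carbinols, primary chlorides and alkenes are inert.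

Step 9
Reactants: 17 3,3'-[(3R,4Z,8Z,10S)-4,9-bis(3-chloropropyl)-3,10-dihydroxydodeca-4,8-dienedioyl]bis(4-benzyloxazolidin-2-one)
Product: 18 dimethyl (3R,4Z,8Z,10S)-4,9-bis(3-chloropropyl)-3,10-dihydroxydodeca-4,8-dienedioate
Conditions: K2CO3 (0.3 equiv), MeOH, 0 °C
Reagents that add atoms: methanol CO
Why: Base-catalysed methanolysis (transesterification) of the unhindered N-acyl oxazolidinones releases both auxiliaries and gives the β-hydroxy esters needed for dianion chemistry.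

Step 10
Reactants: 18 dimethyl (3R,4Z,8Z,10S)-4,9-bis(3-chloropropyl)-3,10-dihydroxydodeca-4,8-dienedioate
Product: 19 dimethyl (3R,4Z,8Z,10S)-3,10-dihydroxy-4,9-bis(3-iodopropyl)dodeca-4,8-dienedioate
Conditions: NaI (10 equiv), acetone, reflux
Reagents that add atoms: sodium iodide [Na+].[I-]
Why: Finkelstein exchange makes the primary iodides needed for a low-temperature ring closure.

Step 11
Reactants: 19 dimethyl (3R,4Z,8Z,10S)-3,10-dihydroxy-4,9-bis(3-iodopropyl)dodeca-4,8-dienedioate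
Product: 21 dimethyl (2R,2'S,3Z,3'Z)-3,3'-(butane-1,4-diylidene)bis(2-hydroxycyclohexane-1-carboxylate), via tetralithium alkoxide-enolate 20 (not isolated)
Conditions: LiN(iPr)2 (4.6 equiv), THF, −78 → −20 °C, high dilution; aq. NH4Cl
Reagents that add atoms: none
Why: Twofold 6-exo-tet intramolecular alkylation of the alkoxide–ester enolates (Fráter–Seebach dianions, O–Li cannot β-eliminate) closes rings A and B at once; C2/C2′ and the Z-alkenes are untouched and the C1/C1′ configuration (epimer mixture) is irrelevant here.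

Step 12
Reactants: 21 dimethyl (2R,2'S,3Z,3'Z)-3,3'-(butane-1,4-diylidene)bis(2-hydroxycyclohexane-1-carboxylate); 22 iodomethane (6 equiv)
Product: 24 dimethyl (1R,1'S,2S,2'R,3Z,3'Z)-3,3'-(butane-1,4-diylidene)bis(2-hydroxy-1-methylcyclohexane-1-carboxylate), via tetralithium alkoxide-enolate 23 (not isolated)
Conditions: LiN(iPr)2 (4.6 equiv), THF, −78 → −10 °C; then 22 (6 equiv), −78 → 0 °C; aq. NH4Cl
Reagents that add atoms: none
Why: Fráter–Seebach alkylation of the cyclic alkoxide enolates, in which two molecules of 22 are consumed (one methyl group per ring): MeI adds to C1 anti to the neighbouring O–Li (held axial by A(1,3) strain with the Z-alkylidene), giving Me trans and CO2Me cis to OH in both rings.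

Step 13
Reactants: 24 dimethyl (1R,1'S,2S,2'R,3Z,3'Z)-3,3'-(butane-1,4-diylidene)bis(2-hydroxy-1-methylcyclohexane-1-carboxylate)
Product: 25 dimethyl (1R,1'S,2S,2'R,3Z,3'Z)-3,3'-(butane-1,4-diylidene)bis[1-methyl-2-(triethylsilyloxy)cyclohexane-1-carboxylate]
Conditions: Et3SiOTf (3 equiv), 2,6-lutidine (5 equiv), CH2Cl2, −78 → 0 °C
Reagents that add atoms: triethylsilyl trifluoromethanesulfonate CC[Si](CC)(CC)OS(=O)(=O)C(F)(F)F
Why: Silyl triflate silylation protects the hindered allylic carbinols for the redox and Grignard steps.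

Step 14
Reactants: 25 dimethyl (1R,1'S,2S,2'R,3Z,3'Z)-3,3'-(butane-1,4-diylidene)bis[1-methyl-2-(triethylsilyloxy)cyclohexane-1-carboxylate]
Product: 26 [(3Z,3'Z)-3,3'-(butane-1,4-diylidene)bis[1-methyl-2-(triethylsilyloxy)cyclohexane-3,1-diyl]]dimethanol (ring A 1S,2S; ring B 1R,2R; same spatial arrangement as 25)
Conditions: iBu2AlH (6 equiv), CH2Cl2, −78 → 0 °C; aq. potassium sodium tartrate
Reagents that add atoms: none
Why: Hydride reduction of the neopentyl esters to primary alcohols; no stereocentre is touched.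

Step 15
Reactants: 26 [(3Z,3'Z)-3,3'-(butane-1,4-diylidene)bis[1-methyl-2-(triethylsilyloxy)cyclohexane-3,1-diyl]]dimethanol
Product: 27 (1R,1'S,2S,2'R,3Z,3'Z)-3,3'-(butane-1,4-diylidene)bis[1-methyl-2-(triethylsilyloxy)cyclohexane-1-carbaldehyde]
Conditions: Dess–Martin periodinane (3 equiv), NaHCO3, CH2Cl2, rt
Reagents that add atoms: none
Why: Dess–Martin oxidation gives the non-enolisable dialdehyde (α-quaternary, so no epimerisation or β-elimination).

Step 16
Reactants: 27 (1R,1'S,2S,2'R,3Z,3'Z)-3,3'-(butane-1,4-diylidene)bis[1-methyl-2-(triethylsilyloxy)cyclohexane-1-carbaldehyde]; 28 allylmagnesium bromide (4 equiv)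
Product: 29 1,1'-[(3Z,3'Z)-3,3'-(butane-1,4-diylidene)bis[1-methyl-2-(triethylsilyloxy)cyclohexane-3,1-diyl]]bis(but-3-en-1-ol) (ring centres as in 26; carbinol epimers)
Conditions: CH2=CHCH2MgBr (4 equiv), Et2O, −78 °C; aq. NH4Cl at −78 °C
Reagents that add atoms: none
Why: Carbonyl allylation (Grignard addition) attaches the side-chain carbons; the new carbinol centres form as mixtures and are erased in step 18.

Step 17
Reactants: 29 1,1'-[(3Z,3'Z)-3,3'-(butane-1,4-diylidene)bis[1-methyl-2-(triethylsilyloxy)cyclohexane-3,1-diyl]]bis(but-3-en-1-ol); 30 2-methylbut-2-ene (50 equiv)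
Product: 31 1,1'-[(3Z,3'Z)-3,3'-(butane-1,4-diylidene)bis[1-methyl-2-(triethylsilyloxy)cyclohexane-3,1-diyl]]bis(4-methylpent-3-en-1-ol) (ring centres as in 26; carbinol epimers)
Conditions: second-generation Grubbs catalyst [RuCl2(=CHPh)(PCy3)(H2IMes)] (5 mol %), 30 (50 equiv), CH2Cl2, 40 °C, sealed
Reagents that add atoms: none
Why: Olefin cross-metathesis turns each terminal vinyl into the trisubstituted prenyl-type alkene; the hindered trisubstituted ring alkylidenes do not react.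

Step 18
Reactants: 31 1,1'-[(3Z,3'Z)-3,3'-(butane-1,4-diylidene)bis[1-methyl-2-(triethylsilyloxy)cyclohexane-3,1-diyl]]bis(4-methylpent-3-en-1-ol)
Product: 32 1,1'-[(1R,1'S,2S,2'R,3Z,3'Z)-3,3'-(butane-1,4-diylidene)bis[1-methyl-2-(triethylsilyloxy)cyclohexane-3,1-diyl]]bis(4-methylpent-3-en-1-one)
Conditions: Dess–Martin periodinane (3 equiv), NaHCO3, CH2Cl2, 0 °C → rt
Reagents that add atoms: none
Why: Buffered Dess–Martin oxidation gives the β,γ-unsaturated ketones without moving the double bonds into conjugation.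

Step 19
Reactants: 32 1,1'-[(1R,1'S,2S,2'R,3Z,3'Z)-3,3'-(butane-1,4-diylidene)bis[1-methyl-2-(triethylsilyloxy)cyclohexane-3,1-diyl]]bis(4-methylpent-3-en-1-one)
Product: 33 1,1'-[(1R,1'S,2S,2'R,3Z,3'Z)-3,3'-(butane-1,4-diylidene)bis(2-hydroxy-1-methylcyclohexane-3,1-diyl)]bis(4-methylpent-3-en-1-one)
Conditions: HF·pyridine, pyridine, THF, 0 °C → rt
Reagents that add atoms: none
Why: Buffered fluoride desilylation frees both carbinols without retro-aldol cleavage of the β-hydroxy ketones or enone isomerisation.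

**Compound list**

1 | methyl 2-[bis(2,2,2-trifluoroethoxy)phosphoryl]acetate | COC(=O)CP(=O)(OCC(F)(F)F)OCC(F)(F)F | starting material
2 | 1-chloro-3-iodopropane | ClCCCI | starting material
3 | sodium carbanion of 1 | [Na+].COC(=O)[CH-]P(=O)(OCC(F)(F)F)OCC(F)(F)F | intermediate (not isolated)
4 | methyl 2-[bis(2,2,2-trifluoroethoxy)phosphoryl]-5-chloropentanoate (racemic) | COC(=O)C(CCCCl)P(=O)(OCC(F)(F)F)OCC(F)(F)F | intermediate
5 | 2,5-dimethoxytetrahydrofuran (cis/trans mixture) | COC1CCC(OC)O1 | starting material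
6 | butanedial | O=CCCC=O | intermediate
7 | potassium carbanion of 4 | [K+].COC(=O)[C-](CCCCl)P(=O)(OCC(F)(F)F)OCC(F)(F)F | intermediate (not isolated)
8 | dimethyl (2Z,6Z)-2,7-bis(3-chloropropyl)octa-2,6-dienedioate | COC(=O)/C(CCCCl)=C\CC/C=C(/CCCCl)C(=O)OC | intermediate
9 | (2Z,6Z)-2,7-bis(3-chloropropyl)octa-2,6-diene-1,8-diol | OC/C(CCCCl)=C\CC/C=C(/CCCCl)CO | intermediate
10 | (2Z,6Z)-2,7-bis(3-chloropropyl)octa-2,6-dienedial | O=C/C(CCCCl)=C\CC/C=C(/CCCCl)C=O | intermediate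
11 | 4-benzyl-3-(chloroacetyl)oxazolidin-2-one (one enantiomer; hand of the auxiliary not drawn in 11–17, F3 or F4) | O=C1OCC(Cc2ccccc2)N1C(=O)CCl | starting material
12 | (Z)-dibutylboron enolate of 11 | O=C1OCC(Cc2ccccc2)N1/C(OB(CCCC)CCCC)=C/Cl | intermediate (not isolated)
13 | 4-benzyl-3-[(2R,3S,4Z,8Z)-2-chloro-4,9-bis(3-chloropropyl)-3-hydroxy-10-oxodeca-4,8-dienoyl]oxazolidin-2-one | O=C1OCC(Cc2ccccc2)N1C(=O)[C@H](Cl)[C@@H](O)/C(CCCCl)=C\CC/C=C(/CCCCl)C=O | intermediate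
14 | 4-benzyl-3-(chloroacetyl)oxazolidin-2-one (enantiomer of 11) | O=C1OCC(Cc2ccccc2)N1C(=O)CCl | starting material
15 | (Z)-dibutylboron enolate of 14 (enantiomer of enolate 12) | O=C1OCC(Cc2ccccc2)N1/C(OB(CCCC)CCCC)=C/Cl | intermediate (not isolated)
16 | 3,3'-[(2R,3S,4Z,8Z,10R,11S)-2,11-dichloro-4,9-bis(3-chloropropyl)-3,10-dihydroxydodeca-4,8-dienedioyl]bis(4-benzyloxazolidin-2-one) (meso) | O=C1OCC(Cc2ccccc2)N1C(=O)[C@H](Cl)[C@@H](O)/C(CCCCl)=C\CC/C=C(/CCCCl)[C@@H](O)[C@H](Cl)C(=O)N1C(Cc2ccccc2)COC1=O | intermediate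
17 | 3,3'-[(3R,4Z,8Z,10S)-4,9-bis(3-chloropropyl)-3,10-dihydroxydodeca-4,8-dienedioyl]bis(4-benzyloxazolidin-2-one) (meso) | O=C1OCC(Cc2ccccc2)N1C(=O)C[C@@H](O)/C(CCCCl)=C\CC/C=C(/CCCCl)[C@@H](O)CC(=O)N1C(Cc2ccccc2)COC1=O | intermediate
18 | dimethyl (3R,4Z,8Z,10S)-4,9-bis(3-chloropropyl)-3,10-dihydroxydodeca-4,8-dienedioate (meso) | COC(=O)C[C@@H](O)/C(CCCCl)=C\CC/C=C(/CCCCl)[C@@H](O)CC(=O)OC | intermediate
19 | dimethyl (3R,4Z,8Z,10S)-3,10-dihydroxy-4,9-bis(3-iodopropyl)dodeca-4,8-dienedioate (meso) | COC(=O)C[C@@H](O)/C(CCCI)=C\CC/C=C(/CCCI)[C@@H](O)CC(=O)OC | intermediate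
20 | tetralithium bis(alkoxide ester enolate) of 19 | [Li+].[Li+].[Li+].[Li+].COC([O-])=C[C@@H]([O-])/C(CCCI)=C\CC/C=C(/CCCI)[C@@H]([O-])C=C([O-])OC | intermediate (not isolated)
21 | dimethyl (2R,2'S,3Z,3'Z)-3,3'-(butane-1,4-diylidene)bis(2-hydroxycyclohexane-1-carboxylate) (C1/C1' epimer mixture) | COC(=O)C1CCC/C(=C/CC/C=C2/CCCC(C(=O)OC)[C@@H]2O)[C@@H]1O | intermediate
22 | iodomethane | CI | starting material
23 | tetralithium bis(alkoxide ester enolate) of 21 | [Li+].[Li+].[Li+].[Li+].COC([O-])=C1CCC/C(=C/CC/C=C2/CCCC(=C([O-])OC)[C@@H]2[O-])[C@@H]1[O-] | intermediate (not isolated)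
24 | dimethyl (1R,1'S,2S,2'R,3Z,3'Z)-3,3'-(butane-1,4-diylidene)bis(2-hydroxy-1-methylcyclohexane-1-carboxylate) (meso) | COC(=O)[C@]1(C)CCC/C(=C/CC/C=C2/CCC[C@](C)(C(=O)OC)[C@@H]2O)[C@@H]1O | intermediate
25 | dimethyl (1R,1'S,2S,2'R,3Z,3'Z)-3,3'-(butane-1,4-diylidene)bis[1-methyl-2-(triethylsilyloxy)cyclohexane-1-carboxylate] | COC(=O)[C@]1(C)CCC/C(=C/CC/C=C2/CCC[C@](C)(C(=O)OC)[C@@H]2O[Si](CC)(CC)CC)[C@@H]1O[Si](CC)(CC)CC | intermediate
26 | [(3Z,3'Z)-3,3'-(butane-1,4-diylidene)bis[1-methyl-2-(triethylsilyloxy)cyclohexane-3,1-diyl]]dimethanol (ring A 1S,2S; ring B 1R,2R) | OC[C@]1(C)CCC/C(=C/CC/C=C2/CCC[C@](C)(CO)[C@@H]2O[Si](CC)(CC)CC)[C@@H]1O[Si](CC)(CC)CC | intermediate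
27 | (1R,1'S,2S,2'R,3Z,3'Z)-3,3'-(butane-1,4-diylidene)bis[1-methyl-2-(triethylsilyloxy)cyclohexane-1-carbaldehyde] | O=C[C@]1(C)CCC/C(=C/CC/C=C2/CCC[C@](C)(C=O)[C@@H]2O[Si](CC)(CC)CC)[C@@H]1O[Si](CC)(CC)CC | intermediate
28 | allylmagnesium bromide (1.0 M in Et2O) | C=CC[Mg]Br | starting material
29 | 1,1'-[(3Z,3'Z)-3,3'-(butane-1,4-diylidene)bis[1-methyl-2-(triethylsilyloxy)cyclohexane-3,1-diyl]]bis(but-3-en-1-ol) (ring A 1S,2S; ring B 1R,2R; carbinol epimers) | C=CCC(O)[C@]1(C)CCC/C(=C/CC/C=C2/CCC[C@](C)(C(O)CC=C)[C@@H]2O[Si](CC)(CC)CC)[C@@H]1O[Si](CC)(CC)CC | intermediate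
30 | 2-methylbut-2-ene | CC=C(C)C | starting material
31 | 1,1'-[(3Z,3'Z)-3,3'-(butane-1,4-diylidene)bis[1-methyl-2-(triethylsilyloxy)cyclohexane-3,1-diyl]]bis(4-methylpent-3-en-1-ol) (ring A 1S,2S; ring B 1R,2R; carbinol epimers) | CC(C)=CCC(O)[C@]1(C)CCC/C(=C/CC/C=C2/CCC[C@](C)(C(O)CC=C(C)C)[C@@H]2O[Si](CC)(CC)CC)[C@@H]1O[Si](CC)(CC)CC | intermediate
32 | 1,1'-[(1R,1'S,2S,2'R,3Z,3'Z)-3,3'-(butane-1,4-diylidene)bis[1-methyl-2-(triethylsilyloxy)cyclohexane-3,1-diyl]]bis(4-methylpent-3-en-1-one) | CC(C)=CCC(=O)[C@]1(C)CCC/C(=C/CC/C=C2/CCC[C@](C)(C(=O)CC=C(C)C)[C@@H]2O[Si](CC)(CC)CC)[C@@H]1O[Si](CC)(CC)CC | intermediate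
33 | 1,1'-[(1R,1'S,2S,2'R,3Z,3'Z)-3,3'-(butane-1,4-diylidene)bis(2-hydroxy-1-methylcyclohexane-3,1-diyl)]bis(4-methylpent-3-en-1-one) (meso; CNP0297042.2) | CC(C)=CCC(=O)[C@]1(C)CCC/C(=C/CC/C=C2/CCC[C@](C)(C(=O)CC=C(C)C)[C@@H]2O)[C@@H]1O | target

**Totals**

Total step count: 19. Longest linear sequence: 18 steps (1 → 33 through steps 1 and 3–19; step 2 is a one-step side branch).

**Three steps most likely to fail, each with a fallback**

Step 6. The mono-aldol on a symmetric dialdehyde risks over-addition, and the excess Z-enal must be handled and recovered without isomerising. The fallback sets out from diol 9 and differentiates the termini before any aldehyde is made. Monosilylation (tBuMe2SiCl 1.0 equiv, imidazole, DMF; diol and bis-ether recycled) gives (2Z,6Z)-8-[(tert-butyldimethylsilyl)oxy]-2,7-bis(3-chloropropyl)octa-2,6-dien-1-ol F1. TEMPO/PhI(OAc)2 oxidises it to (2Z,6Z)-8-[(tert-butyldimethylsilyl)oxy]-2,7-bis(3-chloropropyl)octa-2,6-dienal F2. The same boron enolate 12 adds to this single aldehyde to give 4-benzyl-3-[(2R,3S,4Z,8Z)-10-[(tert-butyldimethylsilyl)oxy]-2-chloro-4,9-bis(3-chloropropyl)-3-hydroxydeca-4,8-dienoyl]oxazolidin-2-one F3. HF·pyridine removes the silyl group to give 4-benzyl-3-[(2R,3S,4Z,8Z)-2-chloro-4,9-bis(3-chloropropyl)-3,10-dihydroxydeca-4,8-dienoyl]oxazolidin-2-one F4. TEMPO/PhI(OAc)2, which oxidises only the primary allylic alcohol, brings the material back to the route at 13.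

Step 8. The zinc enolate formed on dechlorination can lose the β-oxygen (elimination) or undergo retro-aldol. The fallback sets out from 16 and removes chlorine through an epoxide instead. K2CO3 (2.5 equiv) in MeOH closes both chlorohydrins to cis-glycidates (inversion at C–Cl, carbinol carbon untouched) and methanolyses both imides, giving dimethyl (2S,2'R,3S,3'R)-3,3'-[(1Z,5Z)-1,6-bis(3-chloropropyl)hexa-1,5-diene-1,6-diyl]bis(oxirane-2-carboxylate) F5. SmI2 with Me2NCH2CH2OH in THF at −78 °C then cleaves each epoxy ester reductively at the α-carbon, leaving the β-oxygen in place, and comes back to the route at 18.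

Step 11. In the double dianion ring closure the free lithium alkoxides can O-alkylate (tetrahydropyran formation), and the base can eliminate HI. The fallback sets out from 19 and removes the free alkoxide from the cyclisation. Et3SiOTf/2,6-lutidine gives dimethyl (3R,4Z,8Z,10S)-4,9-bis(3-iodopropyl)-3,10-bis(triethylsilyloxy)dodeca-4,8-dienedioate F6. KN(SiMe3)2 (2.2 equiv) in THF at −78 °C cyclises it as the mono-enolates to dimethyl (2R,2'S,3Z,3'Z)-3,3'-(butane-1,4-diylidene)bis[2-(triethylsilyloxy)cyclohexane-1-carboxylate] F7. HF·pyridine then frees the carbinols and returns to the route at 21, so the methylation of step 12 is still run on the alkoxide enolate.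

Further compounds
F1 | step 6 | (2Z,6Z)-8-[(tert-butyldimethylsilyl)oxy]-2,7-bis(3-chloropropyl)octa-2,6-dien-1-ol | OC/C(CCCCl)=C\CC/C=C(/CCCCl)CO[Si](C)(C)C(C)(C)C
F2 | step 6 | (2Z,6Z)-8-[(tert-butyldimethylsilyl)oxy]-2,7-bis(3-chloropropyl)octa-2,6-dienal | O=C/C(CCCCl)=C\CC/C=C(/CCCCl)CO[Si](C)(C)C(C)(C)C
F3 | step 6 | 4-benzyl-3-[(2R,3S,4Z,8Z)-10-[(tert-butyldimethylsilyl)oxy]-2-chloro-4,9-bis(3-chloropropyl)-3-hydroxydeca-4,8-dienoyl]oxazolidin-2-one | O=C1OCC(Cc2ccccc2)N1C(=O)[C@H](Cl)[C@@H](O)/C(CCCCl)=C\CC/C=C(/CCCCl)CO[Si](C)(C)C(C)(C)C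
F4 | step 6 | 4-benzyl-3-[(2R,3S,4Z,8Z)-2-chloro-4,9-bis(3-chloropropyl)-3,10-dihydroxydeca-4,8-dienoyl]oxazolidin-2-one | O=C1OCC(Cc2ccccc2)N1C(=O)[C@H](Cl)[C@@H](O)/C(CCCCl)=C\CC/C=C(/CCCCl)CO
F5 | step 8 | dimethyl (2S,2'R,3S,3'R)-3,3'-[(1Z,5Z)-1,6-bis(3-chloropropyl)hexa-1,5-diene-1,6-diyl]bis(oxirane-2-carboxylate) | COC(=O)[C@H]1O[C@H]1/C(CCCCl)=C\CC/C=C(/CCCCl)[C@H]1O[C@H]1C(=O)OC
F6 | step 11 | dimethyl (3R,4Z,8Z,10S)-4,9-bis(3-iodopropyl)-3,10-bis(triethylsilyloxy)dodeca-4,8-dienedioate | COC(=O)C[C@@H](O[Si](CC)(CC)CC)/C(CCCI)=C\CC/C=C(/CCCI)[C@@H](O[Si](CC)(CC)CC)CC(=O)OC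
F7 | step 11 | dimethyl (2R,2'S,3Z,3'Z)-3,3'-(butane-1,4-diylidene)bis[2-(triethylsilyloxy)cyclohexane-1-carboxylate] (C1/C1' epimer mixture) | COC(=O)C1CCC/C(=C/CC/C=C2/CCCC(C(=O)OC)[C@@H]2O[Si](CC)(CC)CC)[C@@H]1O[Si](CC)(CC)CC
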